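**Plan**

- Retrosynthesis: the allyl-masked carboxyl of ring B and the C3–CH2OH bond of ring A (ortho to the C2 phenol) are cut first. Ring A is then opened at C1–C2 and C5–C6, and last the acyl–O4' bond of a but-2-ynoate ester is cut.
- Enabling feature: in ring A the C1–C6 edge (C1 bearing the ester carbonyl, C6 the methyl) has the substitution of a but-2-ynoate, and C2–C3–C4–C5 with oxygen on C2 and C4 is a 1,3-dioxygenated butadiene. The crowded 2,6-disubstituted aroyl–O4' bond can therefore be made as an ordinary acylation with an unencumbered alkynoic acid.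
- Forward: ring B is bought as 2,5-dimethylresorcinol, carboxylated, allylated and acylated at O4' with but-2-ynoic acid. Ring A, the only ring constructed, is grown on this ester by (4+2) cycloaddition with a 1,3-dimethoxy-1-silyloxybutadiene and loss of methanol.
- End game: boron-templated hydroxymethylation at C3, then deallylation with zerovalent palladium.
- Stereochemistry: the target has no stereocentre. The one sp3 centre of the cycloadduct is erased on aromatisation, and regiochemistry is dictated by the polarised diene.

Key step: step 5

Assumption: the ketene acetal geometry of the diene (drawn Z) is taken as immaterial because that carbon ends as sp2 C2 of ring A; 2,5-dimethylresorcinol, but-2-ynoic acid and methyl (E)-3-methoxybut-2-enoate are taken as purchasable.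

**Route**

Step 1
Reactants: 1 2,5-dimethylresorcinol
Product: 2 2,4-dihydroxy-3,6-dimethylbenzoic acid
Conditions: KHCO3 (5 equiv), H2O, CO2 (1 atm), 100 °C; then HCl, 0 °C
Reagents that add atoms: carbon dioxide, O=C=O; potassium hydrogencarbonate, [K+].OC([O-])=O (the two interconvert and together supply the carboxyl group)
Why: Kolbe–Schmitt carboxylation of the resorcinol should place the carboxyl ortho to one hydroxyl and para to the other, and because C2 is blocked by methyl the two equivalent free ring positions lead to a single acid.

Step 2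
Reactants: 2 2,4-dihydroxy-3,6-dimethylbenzoic acid
Product: 3 allyl 2,4-dihydroxy-3,6-dimethylbenzoate
Conditions: allyl bromide (1.1 equiv), KHCO3 (1.2 equiv), DMF, 23 °C
Reagents that add atoms: allyl bromide, C=CCBr
Why: SN2 O-alkylation of the carboxylate should be selective because hydrogencarbonate ionises only the carboxylic acid and leaves both phenols protonated.

Step 3
Reactants: 3 allyl 2,4-dihydroxy-3,6-dimethylbenzoate; 4 but-2-ynoic acid
Product: 5 allyl 4-(but-2-ynoyloxy)-2-hydroxy-3,6-dimethylbenzoate
Conditions: DCC (1.1 equiv), DMAP (5 mol %), CH2Cl2, −20 → 0 °C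
Reagents that add atoms: none
Why: Steglich esterification should acylate only the 4-OH, since the 2-OH is held in a hydrogen bond to the ester carbonyl and flanked on both sides, while the low temperature and small DMAP loading limit conjugate addition to the ynoate.

Step 4
Reactants: 6 methyl (E)-3-methoxybut-2-enoate
Product: 8 (Z)-[(1,3-dimethoxybuta-1,3-dien-1-yl)oxy]trimethylsilane, via lithium dienolate 7 (not isolated)
Conditions: LiN(iPr)2 (1.1 equiv), THF, −78 °C; then Me3SiCl (1.2 equiv), −78 → 0 °C; pentane, filtration, distillation
Reagents that add atoms: chlorotrimethylsilane, C[Si](C)(C)Cl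
Why: Kinetic γ-deprotonation of the β-methoxy enoate (the methyl group lies cis to the carbonyl) gives the extended lithium dienolate, and its oxygen terminus should be trapped by the hard silyl chloride (silyl ketene acetal formation).

Step 5
Reactants: 5 allyl 4-(but-2-ynoyloxy)-2-hydroxy-3,6-dimethylbenzoate; 8 (Z)-[(1,3-dimethoxybuta-1,3-dien-1-yl)oxy]trimethylsilane
Product: 12 allyl 2-hydroxy-4-[(2-hydroxy-4-methoxy-6-methylbenzoyl)oxy]-3,6-dimethylbenzoate, via aryl silyl ether 9 (not isolated), via cyclohexadiene cycloadduct 10 (not isolated), via bis-silyl ether 11 (not isolated)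
Conditions: MeC(OSiMe3)=NSiMe3 (BSA, 1.2 equiv), toluene, 23 °C; then 8 (2.5 equiv), 110 °C, sealed tube; then 1 M HCl, THF, 23 °C
Reagents that add atoms: none
Why: N,O-bis(trimethylsilyl)acetamide first caps the acidic 2'-OH of 5 as silyl ether 9, so that no diene is consumed by proton transfer. The electron-rich diene 8 then adds to the aryl ynoate, whose phenolic ester oxygen makes it a better acceptor than an alkyl but-2-ynoate, in an asynchronous normal-demand (4+2) cycloaddition (closest known reaction type: Diels–Alder reaction of 1,1,3-trioxygenated Brassard-type dienes with acetylenic esters), closing ring A as a six-membered carbocycle by intermolecular (4+2) annulation through the C5–C6 and C1–C2 bonds to give cyclohexa-1,4-diene 10. The selectivity needed is regiochemical and is secured by matched polarisation: the CH2 end of the diene, the nucleophilic terminus of a vinylogous ketene acetal, attacks the methyl-bearing β-carbon of the ynoate (future C6), and the ketal carbon joins the α-carbon (future C1). The methyl silyl ketal at C2 of 10 ionises easily because the cation is stabilised by the C4 enol ether, so methanol should be lost in the hot solution to give arene 11 with C2–OSiMe3 and C4–OMe in place. The only stereocentre formed (C2 of 10, racemic and uncontrolled) vanishes in this aromatisation, and dilute acid then cleaves both aryl silyl ethers while the allyl ester and the shielded diaryl ester should stay intact.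

Step 6
Reactants: 12 allyl 2-hydroxy-4-[(2-hydroxy-4-methoxy-6-methylbenzoyl)oxy]-3,6-dimethylbenzoate
Product: 14 allyl 2-hydroxy-4-{[2-hydroxy-3-(hydroxymethyl)-4-methoxy-6-methylbenzoyl]oxy}-3,6-dimethylbenzoate, via benzodioxaborin 13 (not isolated)
Conditions: PhB(OH)2 (1.5 equiv), (CH2O)n (5 equiv), EtCO2H (0.2 equiv), toluene, reflux, Dean–Stark; then propane-1,3-diol (10 equiv), THF, 23 °C
Reagents that add atoms: paraformaldehyde (reacts as formaldehyde), C=O
Why: In the Nagata ortho-hydroxymethylation the C2 phenol forms an aryl phenylboronate that binds formaldehyde and delivers it through a six-membered transition state to C3, the one hydrogen-bearing carbon next to a phenolic oxygen in either ring, and exchange with propane-1,3-diol should then release the salicyl alcohol from boron.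

Step 7
Reactants: 14 allyl 2-hydroxy-4-{[2-hydroxy-3-(hydroxymethyl)-4-methoxy-6-methylbenzoyl]oxy}-3,6-dimethylbenzoate
Product: 15 3α-hydroxybarbatic acid, 2-hydroxy-4-{[2-hydroxy-3-(hydroxymethyl)-4-methoxy-6-methylbenzoyl]oxy}-3,6-dimethylbenzoic acid
Conditions: Pd(PPh3)4 (5 mol %), PhNHMe (3 equiv), THF, 23 °C; then 1 M HCl wash
Reagents that add atoms: none
Why: In this Tsuji–Trost deallylation zerovalent palladium ionises the allyl ester to a π-allyl complex that is captured by N-methylaniline, a nucleophile too weak to attack the hindered diaryl ester, so the free acid, both phenols and the benzylic alcohol should emerge untouched.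

**Compound list**

1 | 2,5-dimethylresorcinol (2,5-dimethylbenzene-1,3-diol) | Cc1cc(O)c(C)c(O)c1 | starting material
2 | 2,4-dihydroxy-3,6-dimethylbenzoic acid | Cc1cc(O)c(C)c(O)c1C(=O)O | intermediate
3 | allyl 2,4-dihydroxy-3,6-dimethylbenzoate | Cc1cc(O)c(C)c(O)c1C(=O)OCC=C | intermediate
4 | but-2-ynoic acid | CC#CC(=O)O | starting material
5 | allyl 4-(but-2-ynoyloxy)-2-hydroxy-3,6-dimethylbenzoate | CC#CC(=O)Oc1cc(C)c(C(=O)OCC=C)c(O)c1C | intermediate
6 | methyl (E)-3-methoxybut-2-enoate | CO/C(C)=C/C(=O)OC | starting material
7 | lithium (1E)-1,3-dimethoxybuta-1,3-dien-1-olate (lithium dienolate of 6, formed in the flask of step 4) | C=C(OC)/C=C(/OC)[O-].[Li+] | intermediate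
8 | (Z)-[(1,3-dimethoxybuta-1,3-dien-1-yl)oxy]trimethylsilane | C=C(OC)/C=C(/OC)O[Si](C)(C)C | intermediate
9 | allyl 4-(but-2-ynoyloxy)-3,6-dimethyl-2-(trimethylsilyloxy)benzoate (formed in the flask of step 5) | CC#CC(=O)Oc1cc(C)c(C(=O)OCC=C)c(O[Si](C)(C)C)c1C | intermediate
10 | allyl 4-{[4,6-dimethoxy-2-methyl-6-(trimethylsilyloxy)cyclohexa-1,4-diene-1-carbonyl]oxy}-3,6-dimethyl-2-(trimethylsilyloxy)benzoate, racemic at the ketal carbon (formed in the flask of step 5) | COC1=CC(OC)(O[Si](C)(C)C)C(C(=O)Oc2cc(C)c(C(=O)OCC=C)c(O[Si](C)(C)C)c2C)=C(C)C1 | intermediate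
11 | allyl 4-{[4-methoxy-6-methyl-2-(trimethylsilyloxy)benzoyl]oxy}-3,6-dimethyl-2-(trimethylsilyloxy)benzoate (formed in the flask of step 5) | COc1cc(C)c(C(=O)Oc2cc(C)c(C(=O)OCC=C)c(O[Si](C)(C)C)c2C)c(O[Si](C)(C)C)c1 | intermediate
12 | allyl 2-hydroxy-4-[(2-hydroxy-4-methoxy-6-methylbenzoyl)oxy]-3,6-dimethylbenzoate | COc1cc(C)c(C(=O)Oc2cc(C)c(C(=O)OCC=C)c(O)c2C)c(O)c1 | intermediate
13 | allyl 2-hydroxy-4-[(5-methoxy-7-methyl-2-phenyl-4H-1,3,2-benzodioxaborinine-8-carbonyl)oxy]-3,6-dimethylbenzoate (formed in the flask of step 6) | COc1cc(C)c(C(=O)Oc2cc(C)c(C(=O)OCC=C)c(O)c2C)c2OB(c3ccccc3)OCc12 | intermediate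
14 | allyl 2-hydroxy-4-{[2-hydroxy-3-(hydroxymethyl)-4-methoxy-6-methylbenzoyl]oxy}-3,6-dimethylbenzoate | COc1cc(C)c(C(=O)Oc2cc(C)c(C(=O)OCC=C)c(O)c2C)c(O)c1CO | intermediate
15 | 3α-hydroxybarbatic acid, 2-hydroxy-4-{[2-hydroxy-3-(hydroxymethyl)-4-methoxy-6-methylbenzoyl]oxy}-3,6-dimethylbenzoic acid | COc1cc(C)c(C(=O)Oc2cc(C)c(C(=O)O)c(O)c2C)c(O)c1CO | target

**Step count and risks**

Total step count: 7. Longest linear sequence: 6 steps (steps 1, 2, 3, 5, 6, 7); step 4 makes the diene on a side branch.

Steps most likely to fail:

1. Step 5. The cycloaddition to the β-methyl ynoate may be slower than thermal decay of the diene (silyl migration from oxygen to carbon, oligomerisation), or conjugate addition may stop at an open-chain adduct without ring closure. In the fallback ring A would be brought in ready-made and the aroyl–O4' bond formed last by classical depside esterification. Commercial methyl 2,4-dihydroxy-6-methylbenzoate (methyl orsellinate) would be methylated at its unchelated 4-OH (MeI, K2CO3, acetone) to methyl 2-hydroxy-4-methoxy-6-methylbenzoate F1. Saponification (KOH, DMSO/H2O, 80 °C; cold acidification) would give 2-hydroxy-4-methoxy-6-methylbenzoic acid F2. F2 would then be condensed with the free 4-OH of compound 3 by trifluoroacetic anhydride in toluene at 23 °C. This branch sets out from compound 3 and rejoins the route at compound 12.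

2. Step 6. The hydrogen-bonded C2 phenol may fail to form the aryl boronate, so that untemplated acid-catalysed attack of formaldehyde and diarylmethane condensation of the salicyl alcohol take over. In the fallback, setting out from compound 12, titanium-directed ortho-formylation (Cl2CHOMe, TiCl4, CH2Cl2, 0 °C; Rieche formylation) would place a formyl group at C3 to give allyl 4-[(3-formyl-2-hydroxy-4-methoxy-6-methylbenzoyl)oxy]-2-hydroxy-3,6-dimethylbenzoate F3. Reduction of the aldehyde with NaBH4 (THF/MeOH, −20 °C) would then give the benzylic alcohol, rejoining the route at compound 14.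

3. Step 1. The carboxylation is reversible and the β-resorcylic acid may lose CO2 again during acidification and isolation, leaving mostly recovered resorcinol. In the fallback, setting out from compound 1, the carboxyl carbon would be introduced at the aldehyde oxidation level by Vilsmeier–Haack formylation (POCl3, DMF; aqueous hydrolysis) to give 2,4-dihydroxy-3,6-dimethylbenzaldehyde F4. Pinnick oxidation (NaClO2, NaH2PO4, 2-methylbut-2-ene, tBuOH/H2O) would then give the acid, rejoining the route at compound 2.

**Further compounds**

F1 | step 5 | methyl 2-hydroxy-4-methoxy-6-methylbenzoate | COc1cc(C)c(C(=O)OC)c(O)c1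
F2 | step 5 | 2-hydroxy-4-methoxy-6-methylbenzoic acid | COc1cc(C)c(C(=O)O)c(O)c1
F3 | step 6 | allyl 4-[(3-formyl-2-hydroxy-4-methoxy-6-methylbenzoyl)oxy]-2-hydroxy-3,6-dimethylbenzoate | COc1cc(C)c(C(=O)Oc2cc(C)c(C(=O)OCC=C)c(O)c2C)c(O)c1C=O
F4 | step 1 | 2,4-dihydroxy-3,6-dimethylbenzaldehyde | Cc1cc(O)c(C)c(O)c1C=O
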